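(The numbers are invented; the result is computed.)

In flask alpha, at 60 °C, the equilibrium constant between intermediate and target is 0.80, against 0.271 in flask delta at 100 °C, while the coupling carries an activation energy of 42.0 kJ mol⁻¹. Two colleagues read this comparison differently.

    starting material + coupling partner → intermediate + released group (k1 = 12 M⁻¹ s⁻¹, Ea1 = 42.0 kJ mol⁻¹)
    intermediate ⇌ target (K2 = 0.80, k2 = 0.47 s⁻¹, Ea2 = 74.0 kJ mol⁻¹, ΔH2 = −28.0 kJ mol⁻¹)
    intermediate ⇌ isomer of the product (K3 = 110, k3 = 0.0066 s⁻¹, Ea3 = 83.0 kJ mol⁻¹, ΔH3 = −74.0 kJ mol⁻¹)
    (constants at 60 °C)

| flask | starting material | coupling partner | temperature | time | remark |
|---|---|---|---|---|---|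
| eta | 10 mM | 30.0 mM | 80 °C | 5.0 s |  |
| alpha | 10 mM | 30.0 mM | 60 °C | 5.0 s |  |
| delta | 10 mM | 30.0 mM | 100 °C | 5.0 s |  |
| zeta | 10 mM | 30.0 mM |  | 5.0 s | at 60 °C until 1.5 s, from then on at 100 °C |

- the constants hold at 60 °C; other temperatures follow from the activation energies and enthalpies

1. the flask with the highest amount of target, in percent of the starting material charged ("all alike" if they lie within 1.5 percentage points) (eta / alpha / delta / zeta / all alike)
2. final target, as a percentage of the starting material charged, in eta
3. final target, as a percentage of the starting material charged, in alpha
4. final target, as a percentage of the starting material charged, in delta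
5. final target, as a percentage of the starting material charged, in zeta

The first colleague holds the coupling view: target follows conversion, so heat pays. Starting material is the limiting reagent, and the integrated rate law leaves 22.3% of the charge uncoupled in alpha after 5.0 s. That is a loss she would heat away.

The second colleague holds the share view, and this reckoning is mine. Intermediate and target relax towards each other with a half-life of 0.0179 s in delta, short against 5.0 s, and 0.655 s in alpha, also shorter than that time, so I treat the two as one pool. Of that pool, target holds K over one plus K, which is 44.4% in alpha and 21.3% in delta, and this share of the pool multiplies whatever fraction of the charge stands in the pool.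

Going from alpha to delta can therefore raise the pool by a factor of 1.29 at best, but it cuts the share by a factor of 2.08. Even a pool holding the whole charge gives 21.3% as target in delta and in zeta, since both end at 100 °C.

Now the corrections. In delta the isomer of the product drains the pool through the part that is intermediate, at 0.129 s⁻¹. If I take the coupling as instant and leave out the backward run from isomer of the product to intermediate, the pool keeps 52.5% of the charge, and target comes to 11.2%.

In alpha the step to the isomer of the product has a far smaller constant than the step to target, so I drop it, but target trails the pool by a relaxation time of 0.946 s. Taking the pool at that earlier moment gives 31.6%. I commit to alpha over delta and zeta, and I reckon eta no further.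

The forecast names alpha, with 27.2% in eta, 30.9% in alpha, 12.6% in delta and 14.5% in zeta, on the ground that heating “lets the target drain through the intermediate into the much more stable isomer”, and its alpha stands under mine and its delta over mine.

Flask alpha gives most: 30.7%, against 27.1% in eta, 12.7% in delta and 14.5% in zeta. The coupling view holds between eta and alpha earlier in the run: at 2.50 s eta stood at 24.1% target and alpha at 17.4%. Delta ended with 0.150% starting material and 40.4% isomer of the product, so the share of 21.3% on the remaining pool gives 12.7%. The neighbour of delta with 7.5 mM of coupling partner ended with 38.5% starting material and 21.0% isomer of the product, so the same share gives 8.63%, and that flask held 8.63% target.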